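**Plan**

1. Retrosynthesis opens the 7-oxabicyclo[2.2.1]heptane (O7; C1 bearing methyl and lying next to the chain-bearing C2; C3; C4; C5H2–C6H2) at C5–C6 and O7–C4 in one cut. Its oxolane ring O7–C1–C6–C5–C4 is the sum of a 2-methyl-2-alkyloxirane (O7, C1, C6) and an isopropenyl group (C5=C4) held 1,4 by the C2–C3 bond, so the whole bicycle comes from an acyclic epoxy alkene.
2. Further cuts: oxirane C1–C6 (sulfur ylide on a methyl ketone), C2–C3 (Ireland–Claisen rearrangement of a tiglyl ester), oxane C–O and C–Br (bromoetherification), the allyl–alkyl bond of the chain (copper-catalysed Grignard coupling), the allylic C–O bond, and back to geraniol.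
3. Forward: geraniol → (S)-linalool → allylic bromide → three-carbon extension → tiglyl ester. The bromo-oxane ring is closed next, the Claisen step joins the five-carbon unit, the ketone is epoxidised, and the last step closes carbocycle and ether bridge together.
4. Stereochemistry: oxane C6 from Sharpless epoxidation; oxane C2/C3 from anti addition to the E-alkene (diastereomers separated); bicycle C2/C3 from the chair Claisen transition state under a chiral boron controller; C1 from Felkin–Anh ylide addition; C4 from the tether.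
5. The oxirane is the temporary ring and iodide the traceless activator; both are consumed in the final step.

Key step: step 12

Assumption: the (R,R)-enantiomer of the boron controller in step 9 is taken as the one that leads to the (2R,3R)-acid; should the sense of induction be the opposite, the (S,S)-controller is used instead.

**Route**

Step 1
Reactants: 1 geraniol
Product: 2 (2S,3S)-2,3-epoxygeraniol
Conditions: Ti(OiPr)4 (5 mol %), L-(+)-diethyl tartrate (6 mol %), t-BuOOH, 4 Å MS, CH2Cl2, −20 °C
Reagents that add atoms: tert-butyl hydroperoxide, CC(C)(C)OO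
Why: Sharpless asymmetric epoxidation of the allylic alcohol, in which the L-(+)-tartrate catalyst delivers oxygen to the face that gives the (2S,3S)-epoxide and so fixes the later carbinol centre, while the remote 6,7-alkene is not touched.

Step 2
Reactants: 2 (2S,3S)-2,3-epoxygeraniol
Product: 4 (S)-linalool, via epoxy iodide 3 (not isolated)
Conditions: PPh3, I2, imidazole, CH2Cl2, 0 °C; then Zn dust, AcOH, EtOH, 25 °C (crude iodide)
Reagents that add atoms: none
Why: Appel iodination of the primary alcohol followed by zinc-induced reductive opening of the 2,3-epoxy iodide gives the tertiary allylic alcohol, and because no bond to C-3 is broken the epoxide configuration becomes the (S)-carbinol.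

Step 3
Reactants: 4 (S)-linalool
Product: 5 (2E,6S)-2,6-dimethylocta-2,7-diene-1,6-diol
Conditions: SeO2 (0.3 equiv), t-BuOOH, salicylic acid (cat.), CH2Cl2, 25 °C
Reagents that add atoms: tert-butyl hydroperoxide, CC(C)(C)OO (terminal oxygen source, passed on through SeO2, O=[Se]=O)
Why: SeO2-catalysed allylic oxidation (ene reaction then [2,3]-shift) selects the (E)-methyl group of the trisubstituted alkene and should leave the vinyl group and the tertiary alcohol alone.

Step 4
Reactants: 5 (2E,6S)-2,6-dimethylocta-2,7-diene-1,6-diol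
Product: 6 (3S,6E)-8-bromo-3,7-dimethylocta-1,6-dien-3-ol
Conditions: CBr4, PPh3, CH2Cl2, −30 → 0 °C; used crude
Reagents that add atoms: carbon tetrabromide, BrC(Br)(Br)Br
Why: Appel bromination exchanges only the primary allylic hydroxyl, since the tertiary alcohol does not form the oxyphosphonium ion at low temperature, and the alkene geometry is kept.

Step 5
Reactants: 6 (3S,6E)-8-bromo-3,7-dimethylocta-1,6-dien-3-ol
Product: 7 (5E,9S)-5,9-dimethylundeca-5,10-diene-1,9-diol
Conditions: ClMg(CH2)3OMgCl (3 equiv, stock solution from 3-chloropropan-1-ol, iPrMgCl and Mg), Li2CuCl4 (3 mol %), THF, −78 → 0 °C; aq. NH4Cl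
Reagents that add atoms: 3-(chloromagnesio)propan-1-olate chloromagnesium salt, Cl[Mg]CCCO[Mg]Cl
Why: Copper-catalysed Grignard coupling with a primary allylic bromide, for which Li2CuCl4 in THF at low temperature favours substitution at the CH2 carbon (SN2, not SN2') with retention of the E geometry, the free hydroxyl costing only one equivalent of reagent.

Step 6
Reactants: 7 (5E,9S)-5,9-dimethylundeca-5,10-diene-1,9-diol
Product: 8 (5E,9S)-9-hydroxy-5,9-dimethylundeca-5,10-dienoic acid
Conditions: TEMPO (cat.), PhI(OAc)2, MeCN/H2O, 25 °C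
Reagents that add atoms: water, O
Why: Oxoammonium (TEMPO) oxidation takes the primary alcohol through the aldehyde hydrate to the acid and touches neither the tertiary alcohol nor the alkenes.

Step 7
Reactants: 8 (5E,9S)-9-hydroxy-5,9-dimethylundeca-5,10-dienoic acid; 9 tiglyl alcohol
Product: 10 (2E)-2-methylbut-2-en-1-yl (5E,9S)-9-hydroxy-5,9-dimethylundeca-5,10-dienoate
Conditions: EDC·HCl, DMAP, CH2Cl2, 0 → 25 °C
Reagents that add atoms: none
Why: Steglich-type carbodiimide esterification acylates the primary allylic alcohol 9, while the hindered tertiary hydroxyl of 8 is not acylated.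

Step 8
Reactants: 10 (2E)-2-methylbut-2-en-1-yl (5E,9S)-9-hydroxy-5,9-dimethylundeca-5,10-dienoate
Product: 11 (2E)-2-methylbut-2-en-1-yl 4-[(2S,3R,6S)-3-bromo-6-ethenyl-2,6-dimethyloxan-2-yl]butanoate
Conditions: 2,4,4,6-tetrabromocyclohexa-2,5-dienone (TBCO), MeNO2, 0 °C; chromatography
Reagents that add atoms: 2,4,4,6-tetrabromocyclohexa-2,5-dien-1-one, O=C1C(Br)=CC(Br)(Br)C=C1Br
Why: Bromoetherification (6-endo bromonium-induced cyclisation) in which the tertiary hydroxyl opens the bromonium ion of the E-alkene at its more substituted carbon in anti fashion, which sets oxane C2 and C3 relative to each other, while the tiglyl alkene is deactivated by its allylic acyloxy group; attack on the two alkene faces is expected to give both diastereomers, from which the (2S,3R,6S) isomer is separated.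

Step 9
Reactants: 11 (2E)-2-methylbut-2-en-1-yl 4-[(2S,3R,6S)-3-bromo-6-ethenyl-2,6-dimethyloxan-2-yl]butanoate
Product: 12 (2R,3R)-2-{2-[(2S,3R,6S)-3-bromo-6-ethenyl-2,6-dimethyloxan-2-yl]ethyl}-3,4-dimethylpent-4-enoic acid
Conditions: (4R,5R)-2-bromo-4,5-diphenyl-1,3-bis{[3,5-bis(trifluoromethyl)phenyl]sulfonyl}-1,3,2-diazaborolidine (1.3 equiv), iPr2NEt, CH2Cl2, −78 °C, then −20 → 4 °C; H2O work-up
Reagents that add atoms: none
Why: Enantioselective Ireland–Claisen rearrangement of a chiral boron ketene acetal, in which the acetal with the C2 chain cis to O–B rearranges through a chair with that chain and the tiglyl methyl both pseudo-equatorial to give the 2,3-syn acid, and the C2-symmetric sulfonamide controller selects the face so that both new centres are (R).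

Step 10
Reactants: 12 (2R,3R)-2-{2-[(2S,3R,6S)-3-bromo-6-ethenyl-2,6-dimethyloxan-2-yl]ethyl}-3,4-dimethylpent-4-enoic acid
Product: 13 (3R,4R)-3-{2-[(2S,3R,6S)-3-bromo-6-ethenyl-2,6-dimethyloxan-2-yl]ethyl}-4,5-dimethylhex-5-en-2-one
Conditions: MeLi (3 equiv), Et2O, −78 → 0 °C; aq. NH4Cl
Reagents that add atoms: methyllithium, [Li]C
Why: Addition of MeLi to the lithium carboxylate stops at the dilithio gem-diolate and gives the methyl ketone on work-up without enolising the α-centre, and the equatorial, neopentyl-type secondary bromide has no antiperiplanar hydrogen for elimination.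

Step 11
Reactants: 13 (3R,4R)-3-{2-[(2S,3R,6S)-3-bromo-6-ethenyl-2,6-dimethyloxan-2-yl]ethyl}-4,5-dimethylhex-5-en-2-one
Product: 14 (2S,3R,6S)-3-bromo-6-ethenyl-2,6-dimethyl-2-{(3R,4R)-4,5-dimethyl-3-[(2S)-2-methyloxiran-2-yl]hex-5-en-1-yl}oxane
Conditions: Me3S+ I−, KN(SiMe3)2, THF, −20 → 0 °C
Reagents that add atoms: trimethylsulfonium iodide, C[S+](C)C.[I-]
Why: Corey–Chaykovsky epoxidation, in which the sulfonium ylide adds irreversibly to the ketone in the Felkin–Anh sense (anti to the branched C4 substituent and past the hydrogen) and so sets the quaternary oxirane carbon as (S), the minor epimer being removed by chromatography.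

Step 12
Reactants: 14 (2S,3R,6S)-3-bromo-6-ethenyl-2,6-dimethyl-2-{(3R,4R)-4,5-dimethyl-3-[(2S)-2-methyloxiran-2-yl]hex-5-en-1-yl}oxane
Product: 16 dactylopyranoid, via iodohydrin 15 (not isolated)
Conditions: LiI, AcOH, THF, 0 → 25 °C; then 2,6-lutidine, fac-Ir(ppy)3 (2 mol %), MeCN, blue LEDs, 25 °C, degassed
Reagents that add atoms: none
Why: Proposed new method: iodide opens the 2,2-disubstituted oxirane of 14 at its CH2 carbon (SN2) to give 15, the excited photocatalyst cleaves the primary C–I bond, the β-hydroxyalkyl radical at C6 adds to the CH2 end (C5) of the isopropenyl group, and the tertiary C4 radical is turned into the C4 cation (iodine-atom transfer then ionisation, or electron transfer to the oxidised photocatalyst), which the hydroxyl on C1 captures with loss of HI to the base. The closest known reaction types are the visible-light atom-transfer radical cyclisation of unactivated alkyl iodides, the titanocene-catalysed radical synthesis of tetrahydrofurans from epoxides and alkenes (which opens an epoxide with the opposite regiochemistry and so cannot deliver this bridge) and the acid-mediated closure of terpinen-4-ol to 1,4-cineole. The carbocycle closes by 6-endo-trig radical C–C bond formation, and the ether bridge by SN1-type capture of the tertiary cation by the 1,4-related hydroxyl across a boat cyclohexane, which closes both oxolane rings of the bicycle at once. C4 is the only new stereocentre and its configuration is fixed by the tether, because the oxygen on C1 can reach only one face of C4, while C1, C2 and C3 are carried through untouched. The step needs 6-endo instead of 5-exo closure, which the 1,1-disubstituted alkene and the branched C3 next to it secure (5-exo would build a quaternary carbon and leave a primary radical that cannot cross over to a cation), and it needs the C–I bond to react before the secondary C–Br bond, which the weaker bond and the hindered, far harder to reduce bromide secure. An alkene formed by proton loss from the cation is the substrate of the known cineole closure and can be returned to 16 by acid.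

**Compound list**

1 | geraniol, (2E)-3,7-dimethylocta-2,6-dien-1-ol | CC(C)=CCC/C(C)=C/CO | starting material
2 | (2S,3S)-2,3-epoxygeraniol, [(2S,3S)-3-methyl-3-(4-methylpent-3-en-1-yl)oxiran-2-yl]methanol | CC(C)=CCC[C@]1(C)O[C@H]1CO | intermediate
3 | (2R,3S)-2-(iodomethyl)-3-methyl-3-(4-methylpent-3-en-1-yl)oxirane (epoxy iodide) | CC(C)=CCC[C@]1(C)O[C@H]1CI | intermediate
4 | (S)-linalool, (3S)-3,7-dimethylocta-1,6-dien-3-ol | C=C[C@@](C)(O)CCC=C(C)C | intermediate
5 | (2E,6S)-2,6-dimethylocta-2,7-diene-1,6-diol | C=C[C@@](C)(O)CC/C=C(\C)CO | intermediate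
6 | (3S,6E)-8-bromo-3,7-dimethylocta-1,6-dien-3-ol | C=C[C@@](C)(O)CC/C=C(\C)CBr | intermediate
7 | (5E,9S)-5,9-dimethylundeca-5,10-diene-1,9-diol | C=C[C@@](C)(O)CC/C=C(\C)CCCCO | intermediate
8 | (5E,9S)-9-hydroxy-5,9-dimethylundeca-5,10-dienoic acid | C=C[C@@](C)(O)CC/C=C(\C)CCCC(O)=O | intermediate
9 | tiglyl alcohol, (2E)-2-methylbut-2-en-1-ol | C/C=C(\C)CO | starting material
10 | (2E)-2-methylbut-2-en-1-yl (5E,9S)-9-hydroxy-5,9-dimethylundeca-5,10-dienoate | C=C[C@@](C)(O)CC/C=C(\C)CCCC(=O)OC/C(C)=C/C | intermediate
11 | (2E)-2-methylbut-2-en-1-yl 4-[(2S,3R,6S)-3-bromo-6-ethenyl-2,6-dimethyloxan-2-yl]butanoate | C=C[C@]1(C)CC[C@@H](Br)[C@](C)(CCCC(=O)OC/C(C)=C/C)O1 | intermediate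
12 | (2R,3R)-2-{2-[(2S,3R,6S)-3-bromo-6-ethenyl-2,6-dimethyloxan-2-yl]ethyl}-3,4-dimethylpent-4-enoic acid | C=C[C@]1(C)CC[C@@H](Br)[C@](C)(CC[C@H]([C@@H](C)C(C)=C)C(O)=O)O1 | intermediate
13 | (3R,4R)-3-{2-[(2S,3R,6S)-3-bromo-6-ethenyl-2,6-dimethyloxan-2-yl]ethyl}-4,5-dimethylhex-5-en-2-one | C=C[C@]1(C)CC[C@@H](Br)[C@](C)(CC[C@H]([C@@H](C)C(C)=C)C(C)=O)O1 | intermediate
14 | (2S,3R,6S)-3-bromo-6-ethenyl-2,6-dimethyl-2-{(3R,4R)-4,5-dimethyl-3-[(2S)-2-methyloxiran-2-yl]hex-5-en-1-yl}oxane | C=C[C@]1(C)CC[C@@H](Br)[C@](C)(CC[C@H]([C@@H](C)C(C)=C)[C@@]2(C)CO2)O1 | intermediate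
15 | (2S,3R,4R)-3-{2-[(2S,3R,6S)-3-bromo-6-ethenyl-2,6-dimethyloxan-2-yl]ethyl}-1-iodo-2,4,5-trimethylhex-5-en-2-ol (iodohydrin) | C=C[C@]1(C)CC[C@@H](Br)[C@](C)(CC[C@H]([C@@H](C)C(C)=C)[C@](C)(O)CI)O1 | intermediate
16 | dactylopyranoid, (2S,3R,6S)-3-bromo-6-ethenyl-2,6-dimethyl-2-{2-[(1R,2R,3R,4S)-1,3,4-trimethyl-7-oxabicyclo[2.2.1]heptan-2-yl]ethyl}oxane | C=C[C@]1(C)CC[C@@H](Br)[C@](C)(CC[C@@H]2[C@@H](C)[C@]3(C)CC[C@@]2(C)O3)O1 | target

**Count**

Total steps: 12. Longest linear sequence: 12 steps (geraniol to 16; tiglyl alcohol enters in step 7).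

**Steps most likely to fail**

Step 12 (proposed new method). The primary radical may close in the 5-exo mode or be reduced before it cyclises. The tertiary cation may lose a proton, or the radical–polar crossover may fail to turn over, before the hydroxyl captures it. The fallback uses known reactions and separates C–C from C–O bond formation; it sets out from 14 and comes back at 16. Compound 14 is opened with LiI/AcOH and iodohydrin 15 is isolated. A Heck-type cyclisation of the unactivated alkyl iodide (Pd(PPh3)4, 1,2,2,6,6-pentamethylpiperidine, benzene, 110 °C) should give (1R,2R,3R)-2-{2-[(2S,3R,6S)-3-bromo-6-ethenyl-2,6-dimethyloxan-2-yl]ethyl}-1,3-dimethyl-4-methylidenecyclohexan-1-ol F1, together with its endocyclic alkene isomer. Catalytic TsOH in CH2Cl2 should then add the tertiary hydroxyl across the ring to the alkene (the 1,4-cineole closure) and give 16.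

Step 8. Closure in the 5-exo mode to the bromo-oxolane, bromination of the tiglyl alkene and weak facial discrimination by the remote carbinol centre would all cut the amount of 11. The fallback sets out from 10 and comes back at 11. Hg(O2CCF3)2 in MeNO2 at −20 °C followed by aqueous KBr (Markovnikov 6-endo oxymercuration) should give the organomercury bromide (2E)-2-methylbut-2-en-1-yl 4-[(2S,3R,6S)-3-(bromomercurio)-6-ethenyl-2,6-dimethyloxan-2-yl]butanoate F2. Radical bromodemercuration (Br2, LiBr, pyridine, O2) then replaces mercury by bromine, with the equatorial bromide 11 expected to predominate. This secures the ring size; the diastereomers still have to be separated at either stage.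

Step 9. Facial control by the controller may be low on this hindered ester, or enolisation and rearrangement may be too slow to compete with decay of the boron ketene acetal. The fallback replaces reagent control by chirality transfer from a carbinol centre; it sets out from 8 and comes back at 12. Compound 8 is esterified (EDC, DMAP) with (1R,2E)-2-methyl-1-(trimethylsilyl)but-2-en-1-ol F3, itself made by oxazaborolidine-catalysed borane reduction of the corresponding acylsilane. This gives (1R,2E)-2-methyl-1-(trimethylsilyl)but-2-en-1-yl (5E,9S)-9-hydroxy-5,9-dimethylundeca-5,10-dienoate F4. Bromoetherification as in step 8 gives (1R,2E)-2-methyl-1-(trimethylsilyl)but-2-en-1-yl 4-[(2S,3R,6S)-3-bromo-6-ethenyl-2,6-dimethyloxan-2-yl]butanoate F5. Ireland–Claisen rearrangement of its silyl ketene acetal (KN(SiMe3)2, Me3SiCl, THF/DMPU, −78 → 25 °C), through the chair with the silyl group pseudo-equatorial, should give (2R,3R,4E)-2-{2-[(2S,3R,6S)-3-bromo-6-ethenyl-2,6-dimethyloxan-2-yl]ethyl}-3,4-dimethyl-5-(trimethylsilyl)pent-4-enoic acid F6. Protodesilylation (TsOH, wet MeCN) then gives 12.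

**Further compounds**

F1 | step 12 | (1R,2R,3R)-2-{2-[(2S,3R,6S)-3-bromo-6-ethenyl-2,6-dimethyloxan-2-yl]ethyl}-1,3-dimethyl-4-methylidenecyclohexan-1-ol | C=C[C@]1(C)CC[C@@H](Br)[C@](C)(CC[C@@H]2[C@@H](C)C(=C)CC[C@@]2(C)O)O1
F2 | step 8 | (2E)-2-methylbut-2-en-1-yl 4-[(2S,3R,6S)-3-(bromomercurio)-6-ethenyl-2,6-dimethyloxan-2-yl]butanoate | C=C[C@]1(C)CC[C@@H]([Hg]Br)[C@](C)(CCCC(=O)OC/C(C)=C/C)O1
F3 | step 9 | (1R,2E)-2-methyl-1-(trimethylsilyl)but-2-en-1-ol | C/C=C(\C)[C@H](O)[Si](C)(C)C
F4 | step 9 | (1R,2E)-2-methyl-1-(trimethylsilyl)but-2-en-1-yl (5E,9S)-9-hydroxy-5,9-dimethylundeca-5,10-dienoate | C=C[C@@](C)(O)CC/C=C(\C)CCCC(=O)O[C@H]([Si](C)(C)C)/C(C)=C/C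
F5 | step 9 | (1R,2E)-2-methyl-1-(trimethylsilyl)but-2-en-1-yl 4-[(2S,3R,6S)-3-bromo-6-ethenyl-2,6-dimethyloxan-2-yl]butanoate | C=C[C@]1(C)CC[C@@H](Br)[C@](C)(CCCC(=O)O[C@H]([Si](C)(C)C)/C(C)=C/C)O1
F6 | step 9 | (2R,3R,4E)-2-{2-[(2S,3R,6S)-3-bromo-6-ethenyl-2,6-dimethyloxan-2-yl]ethyl}-3,4-dimethyl-5-(trimethylsilyl)pent-4-enoic acid | C=C[C@]1(C)CC[C@@H](Br)[C@](C)(CC[C@H]([C@@H](C)/C(C)=C/[Si](C)(C)C)C(O)=O)O1
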